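**Retrosynthetic overview**
- Ring A (C4a, C5, C6, C7, C8, C8a) is a phloroglucinol whose three oxygens must be told apart. C8a, the carbon of the lactone oxygen O1, lies between the two carbon-substituted positions C4a and C8, so ring A is built in a way that leaves O1 as its only free phenol.
- Last ring: the lactone (C2–O1) is closed from a methyl ester onto that phenol. The C8 ketone is then unmasked from a silylated carbinol, and the O7/O4' silyl ethers and the O5 benzyl ether are removed last.
- Ring A: a 4-substituted 3-benzyloxycyclobutenone and a silyloxyalkyne are joined by ketene–alkyne [2+2] cycloaddition (C8a–C8, C7–C6) and ring A is closed by 6π electrocyclisation (C8a–C4a).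
- The cyclobutenone comes from the ketene of (R)-3-phenylglutaric acid monomethyl ester (C4 set by desymmetrising the anhydride) and benzyloxyethyne. The silyloxyalkyne comes from methyl 3-(4-hydroxyphenyl)propanoate via a propargylic alcohol.
- Order of ring formation: ring A, then the pyranone ring.

Key step: step 9

Assumption: the quinine-derived thiourea catalyst is taken to give the R half-ester; if the sense is the opposite, its quinidine-derived pseudoenantiomer is used and nothing else changes.

**Route**

Step 1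
Reactants: 1 3-phenylglutaric anhydride
Product: 2 (3R)-5-methoxy-5-oxo-3-phenylpentanoic acid
Conditions: MeOH (10 equiv), 9-amino-9-deoxy-epi-quinine 3,5-bis(trifluoromethyl)phenyl thiourea (10 mol%), MTBE, rt
Reagents that add atoms: methanol (CO)
Why: Alcoholytic desymmetrisation of a prochiral cyclic anhydride: the bifunctional cinchona thiourea activates methanol by general base catalysis and one of the two enantiotopic carbonyls by hydrogen bonding, which sets the future C4 as R under catalyst control (the half-ester can be enriched further by crystallising an amine salt).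

Step 2
Reactants: 3 benzyl alcohol; 4 trichloroethylene
Product: 7 benzyloxyethyne, via dichlorovinyl ether 5 (not isolated), via lithium acetylide 6 (not isolated)
Conditions: KH, THF, 0 °C; Cl2C=CHCl, −50 °C to rt; n-BuLi (2.4 equiv), −78 °C; MeOH, −78 °C; kept as a cold solution
Reagents that add atoms: none
Why: Alkoxyacetylene synthesis from an alcohol and trichloroethylene: the alkoxide adds to dichloroacetylene formed in the flask, n-BuLi effects dehydrochlorination and chlorine–lithium exchange, and protonation should give the terminal benzyl ynol ether, which is kept below 0 °C because benzyl ynol ethers rearrange on warming; benzyl is chosen so that O5 stays masked until a final neutral hydrogenolysis.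

Step 3
Reactants: 2 (3R)-5-methoxy-5-oxo-3-phenylpentanoic acid; 7 benzyloxyethyne
Product: 10 methyl (3S)-3-[2-(benzyloxy)-4-oxocyclobut-2-en-1-yl]-3-phenylpropanoate, via acid chloride 8 (not isolated), via ketene 9 (not isolated)
Conditions: (COCl)2, DMF (cat.), CH2Cl2, 0 °C to rt; evaporate; then 7 (2 equiv), Et3N (slow addition), Et2O, 0 °C to rt
Reagents that add atoms: none
Why: Dehydrochlorination of the acid chloride gives the aldoketene, which the ynol ether should trap in a ketene–alkyne [2+2] cycloaddition with its nucleophilic terminal carbon on the ketene carbonyl carbon, the known route to 3-alkoxy-4-substituted cyclobutenones from ethoxyacetylene; the ring stereocentre forms unselectively and is lost in step 9, and the acid chloride is neither heated nor stored so that C4 is not scrambled through the symmetrical anhydride.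

Step 4
Reactants: 11 methyl 3-(4-hydroxyphenyl)propanoate
Product: 12 methyl 3-[4-(triisopropylsilyloxy)phenyl]propanoate
Conditions: i-Pr3SiCl, imidazole, DMF, rt
Reagents that add atoms: triisopropylsilyl chloride (CC(C)[Si](Cl)(C(C)C)C(C)C)
Why: Standard silylation of a phenol; the bulky aryl silyl ether should survive the hydride, organometallic and thermal steps that follow.

Step 5
Reactants: 12 methyl 3-[4-(triisopropylsilyloxy)phenyl]propanoate
Product: 13 3-[4-(triisopropylsilyloxy)phenyl]propanal
Conditions: i-Bu2AlH (1.05 equiv), CH2Cl2, −78 °C; MeOH, aq. potassium sodium tartrate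
Reagents that add atoms: none
Why: Partial reduction of a methyl ester: the tetrahedral aluminium hemiacetal is stable at −78 °C and releases the aldehyde only on work-up.

Step 6
Reactants: 13 3-[4-(triisopropylsilyloxy)phenyl]propanal; 14 ethynylmagnesium bromide
Product: 15 rac-5-[4-(triisopropylsilyloxy)phenyl]pent-1-yn-3-ol
Conditions: THF, −78 to 0 °C; aq. NH4Cl
Reagents that add atoms: none
Why: Grignard addition of an acetylide to an aldehyde gives the racemic propargylic alcohol; no control is needed because this carbon becomes the C8 ketone in step 12.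

Step 7
Reactants: 15 rac-5-[4-(triisopropylsilyloxy)phenyl]pent-1-yn-3-ol
Product: 16 rac-triethyl({5-[4-(triisopropylsilyloxy)phenyl]pent-1-yn-3-yl}oxy)silane
Conditions: Et3SiCl, imidazole, CH2Cl2, 0 °C to rt
Reagents that add atoms: chlorotriethylsilane (CC[Si](Cl)(CC)CC)
Why: Standard silylation; the silylated carbinol keeps the ynol ether of step 8 electron-rich (an acyl group would not) and the triethylsilyl ether can later be removed in the presence of aryl triisopropylsilyl ethers.

Step 8
Reactants: 16 rac-triethyl({5-[4-(triisopropylsilyloxy)phenyl]pent-1-yn-3-yl}oxy)silane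
Product: 19 rac-triethyl({1-(triisopropylsilyloxy)-5-[4-(triisopropylsilyloxy)phenyl]pent-1-yn-3-yl}oxy)silane, via lithium acetylide 17 (not isolated), via lithium ynolate 18 (not isolated)
Conditions: n-BuLi, THF, −78 °C; t-BuOOLi (from t-BuOOH and LiN(SiMe3)2), −78 to 0 °C; i-Pr3SiOTf, −78 to 0 °C; Et3N-washed silica
Reagents that add atoms: lithium tert-butyl peroxide ([Li+].[O-]OC(C)(C)C); triisopropylsilyl trifluoromethanesulfonate (CC(C)[Si](C(C)C)(C(C)C)OS(=O)(=O)C(F)(F)F)
Why: Oxidation of a lithium acetylide by lithium tert-butyl peroxide gives the lithium ynolate, which the bulky silyl triflate should trap on oxygen, the general route from terminal alkynes to triisopropylsilyloxyalkynes; the product is handled on base-washed silica because the propargylic silyloxy group makes it acid-labile.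

Step 9
Reactants: 10 methyl (3S)-3-[2-(benzyloxy)-4-oxocyclobut-2-en-1-yl]-3-phenylpropanoate; 19 rac-triethyl({1-(triisopropylsilyloxy)-5-[4-(triisopropylsilyloxy)phenyl]pent-1-yn-3-yl}oxy)silane
Product: 24 methyl (3R)-3-(6-(benzyloxy)-2-hydroxy-3-{1-(triethylsilyloxy)-3-[4-(triisopropylsilyloxy)phenyl]propyl}-4-(triisopropylsilyloxy)phenyl)-3-phenylpropanoate, via vinylketene 20 (not isolated), via cyclobutenone adduct 21 (not isolated), via dienylketene 22 (not isolated), via cyclohexadienone 23 (not isolated)
Conditions: 19 (1.3 equiv), toluene (0.2 M), 80 to 110 °C, sealed tube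
Reagents that add atoms: none
Why: Proposed new method: heating should open cyclobutenone 10 by 4π-conrotatory electrocyclic cleavage to vinylketene 20 (the C4a side chain turning outward), whose ketene C=C adds ynol ether 19 in a [2+2] cycloaddition in which the nucleophilic, alkyl-bearing alkyne carbon bonds to the ketene carbonyl carbon (C8a–C8) and the silyloxy-bearing carbon to the ketene α-carbon (C7–C6), giving 21. Adduct 21 should open (4π) to dienylketene 22, which closes ring A by thermal 6π-disrotatory electrocyclisation between C8a and C4a to dienone 23, and tautomerisation gives phenol 24, whose only free hydroxyl is on the former ketene carbon, C8a. The closest known reaction is the Danheiser benzannulation of 3-alkylcyclobutenones with trialkylsilyloxyalkynes to resorcinol monosilyl ethers; thermal opening of 3-alkoxycyclobutenones to vinylketenes is known from squarate-derived cases, but capture of a 3-alkoxy-4-alkyl vinylketene by an ynol ether has not been shown. No stereocentre is created: C4 lies outside the pericyclic array and is carried through unchanged, the sp3 ring carbon of 10 and of 23 ends as aromatic C4a, and the carbinol carbon is carried as a mixture that converges in step 12. The step needs regioselectivity in the [2+2], which the polarisation of the silyloxyalkyne secures, and outward rotation at C4a, which the preference of alkyl groups for outward rotation and the bulk of the branched side chain should secure, so that no inward-turned vinylketene forms that could shift the C4 hydrogen to the ketene carbon. A silyl ynol ether is used as the ketenophile because, unlike a benzyl ynol ether, it withstands 110 °C.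

Step 10
Reactants: 24 methyl (3R)-3-(6-(benzyloxy)-2-hydroxy-3-{1-(triethylsilyloxy)-3-[4-(triisopropylsilyloxy)phenyl]propyl}-4-(triisopropylsilyloxy)phenyl)-3-phenylpropanoate
Product: 25 (4R)-5-(benzyloxy)-4-phenyl-8-{1-(triethylsilyloxy)-3-[4-(triisopropylsilyloxy)phenyl]propyl}-7-(triisopropylsilyloxy)-3,4-dihydro-2H-chromen-2-one
Conditions: DBU (0.2 equiv), 5 Å molecular sieves, toluene, 50 °C
Reagents that add atoms: none
Why: Base-catalysed intramolecular transesterification: the only free phenol, on C8a, should attack the methyl ester in a 6-exo-trig closure of the lactone ring, the equilibrium being pulled over by uptake of methanol on the sieves, and acid is avoided because the electron-rich benzylic silyl ether at C8 ionises easily.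

Step 11
Reactants: 25 (4R)-5-(benzyloxy)-4-phenyl-8-{1-(triethylsilyloxy)-3-[4-(triisopropylsilyloxy)phenyl]propyl}-7-(triisopropylsilyloxy)-3,4-dihydro-2H-chromen-2-one
Product: 26 (4R)-5-(benzyloxy)-8-{1-hydroxy-3-[4-(triisopropylsilyloxy)phenyl]propyl}-4-phenyl-7-(triisopropylsilyloxy)-3,4-dihydro-2H-chromen-2-one
Conditions: HF·pyridine, pyridine, THF, 0 °C
Reagents that add atoms: none
Why: Selective desilylation: buffered hydrogen fluoride should cleave the secondary alkyl triethylsilyl ether far faster than the hindered aryl triisopropylsilyl ethers, and the weakly acidic, cold medium limits ionisation of the benzylic alcohol.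

Step 12
Reactants: 26 (4R)-5-(benzyloxy)-8-{1-hydroxy-3-[4-(triisopropylsilyloxy)phenyl]propyl}-4-phenyl-7-(triisopropylsilyloxy)-3,4-dihydro-2H-chromen-2-one
Product: 27 (4R)-5-(benzyloxy)-4-phenyl-7-(triisopropylsilyloxy)-8-{3-[4-(triisopropylsilyloxy)phenyl]propanoyl}-3,4-dihydro-2H-chromen-2-one
Conditions: Dess–Martin periodinane, NaHCO3, CH2Cl2, 0 °C to rt
Reagents that add atoms: none
Why: Dess–Martin oxidation of a hindered secondary benzylic alcohol under buffered, non-acidic conditions; both carbinol epimers converge on the C8 ketone and C4 is not enolisable.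

Step 13
Reactants: 27 (4R)-5-(benzyloxy)-4-phenyl-7-(triisopropylsilyloxy)-8-{3-[4-(triisopropylsilyloxy)phenyl]propanoyl}-3,4-dihydro-2H-chromen-2-one
Product: 28 (4R)-5-(benzyloxy)-7-hydroxy-8-[3-(4-hydroxyphenyl)propanoyl]-4-phenyl-3,4-dihydro-2H-chromen-2-one
Conditions: Bu4NF, AcOH (1:1.5), THF, 0 °C
Reagents that add atoms: none
Why: Fluoride cleavage of the two aryl silyl ethers, buffered with acetic acid so that no phenoxide opens the aryl lactone; O5 is still benzylated, so the lactone cannot migrate to it.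

Step 14
Reactants: 28 (4R)-5-(benzyloxy)-7-hydroxy-8-[3-(4-hydroxyphenyl)propanoyl]-4-phenyl-3,4-dihydro-2H-chromen-2-one
Product: 29 (4R)-5,7-dihydroxy-8-[3-(4-hydroxyphenyl)propanoyl]-4-phenyl-3,4-dihydro-2H-chromen-2-one
Conditions: H2 (1 atm), Pd/C, EtOAc, rt
Reagents that add atoms: none
Why: Hydrogenolysis of the aryl benzyl ether on palladium under neutral conditions should free O5 without touching the lactone, the hydrogen-bonded aryl ketone or C4.

**Compound list**

1 | 3-phenylglutaric anhydride (4-phenyloxane-2,6-dione) | O=C1CC(c2ccccc2)CC(=O)O1 | starting material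
2 | (3R)-5-methoxy-5-oxo-3-phenylpentanoic acid | COC(=O)C[C@H](c1ccccc1)CC(=O)O | intermediate
3 | benzyl alcohol | OCc1ccccc1 | starting material
4 | trichloroethylene | ClC=C(Cl)Cl | starting material
5 | benzyl (E)-1,2-dichlorovinyl ether | Cl/C=C(/Cl)OCc1ccccc1 | intermediate
6 | lithium (benzyloxy)acetylide | [Li]C#COCc1ccccc1 | intermediate
7 | benzyloxyethyne, [(ethynyloxy)methyl]benzene | C#COCc1ccccc1 | intermediate
8 | methyl (3S)-5-chloro-5-oxo-3-phenylpentanoate | COC(=O)C[C@H](c1ccccc1)CC(=O)Cl | intermediate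
9 | methyl (3S)-5-oxo-3-phenylpent-4-enoate (ketene) | COC(=O)C[C@H](c1ccccc1)C=C=O | intermediate
10 | methyl (3S)-3-[2-(benzyloxy)-4-oxocyclobut-2-en-1-yl]-3-phenylpropanoate, both epimers at the ring carbon | COC(=O)C[C@H](c1ccccc1)C1C(=O)C=C1OCc1ccccc1 | intermediate
11 | methyl 3-(4-hydroxyphenyl)propanoate | COC(=O)CCc1ccc(O)cc1 | starting material
12 | methyl 3-[4-(triisopropylsilyloxy)phenyl]propanoate | COC(=O)CCc1ccc(O[Si](C(C)C)(C(C)C)C(C)C)cc1 | intermediate
13 | 3-[4-(triisopropylsilyloxy)phenyl]propanal | O=CCCc1ccc(O[Si](C(C)C)(C(C)C)C(C)C)cc1 | intermediate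
14 | ethynylmagnesium bromide | C#C[Mg]Br | starting material
15 | rac-5-[4-(triisopropylsilyloxy)phenyl]pent-1-yn-3-ol | C#CC(O)CCc1ccc(O[Si](C(C)C)(C(C)C)C(C)C)cc1 | intermediate
16 | rac-triethyl({5-[4-(triisopropylsilyloxy)phenyl]pent-1-yn-3-yl}oxy)silane | C#CC(CCc1ccc(O[Si](C(C)C)(C(C)C)C(C)C)cc1)O[Si](CC)(CC)CC | intermediate
17 | lithium acetylide of 16 (lithium on the terminal alkyne carbon) | [Li]C#CC(CCc1ccc(O[Si](C(C)C)(C(C)C)C(C)C)cc1)O[Si](CC)(CC)CC | intermediate
18 | lithium 3-(triethylsilyloxy)-5-[4-(triisopropylsilyloxy)phenyl]pent-1-yn-1-olate (ynolate) | [Li]OC#CC(CCc1ccc(O[Si](C(C)C)(C(C)C)C(C)C)cc1)O[Si](CC)(CC)CC | intermediate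
19 | rac-triethyl({1-(triisopropylsilyloxy)-5-[4-(triisopropylsilyloxy)phenyl]pent-1-yn-3-yl}oxy)silane | CC[Si](CC)(CC)OC(CCc1ccc(O[Si](C(C)C)(C(C)C)C(C)C)cc1)C#CO[Si](C(C)C)(C(C)C)C(C)C | intermediate
20 | methyl (3S,4Z)-5-(benzyloxy)-7-oxo-3-phenylhepta-4,6-dienoate (vinylketene) | COC(=O)C[C@H](c1ccccc1)/C=C(OCc1ccccc1)/C=C=O | intermediate
21 | methyl (3S,4Z)-5-(benzyloxy)-5-(4-oxo-3-{1-(triethylsilyloxy)-3-[4-(triisopropylsilyloxy)phenyl]propyl}-2-(triisopropylsilyloxy)cyclobut-2-en-1-yl)-3-phenylpent-4-enoate, mixture at the ring and carbinol carbons | COC(=O)C[C@H](c1ccccc1)/C=C(OCc1ccccc1)/C1C(=O)C(C(CCc2ccc(O[Si](C(C)C)(C(C)C)C(C)C)cc2)O[Si](CC)(CC)CC)=C1O[Si](C(C)C)(C(C)C)C(C)C | intermediate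
22 | methyl (3S,4Z,6E)-5-(benzyloxy)-9-oxo-3-phenyl-8-{1-(triethylsilyloxy)-3-[4-(triisopropylsilyloxy)phenyl]propyl}-7-(triisopropylsilyloxy)nona-4,6,8-trienoate (dienylketene) | COC(=O)C[C@H](c1ccccc1)/C=C(OCc1ccccc1)/C=C(O[Si](C(C)C)(C(C)C)C(C)C)\C(C(CCc1ccc(O[Si](C(C)C)(C(C)C)C(C)C)cc1)O[Si](CC)(CC)CC)=C=O | intermediate
23 | methyl (3S)-3-(2-(benzyloxy)-6-oxo-5-{1-(triethylsilyloxy)-3-[4-(triisopropylsilyloxy)phenyl]propyl}-4-(triisopropylsilyloxy)cyclohexa-2,4-dien-1-yl)-3-phenylpropanoate, mixture at the ring and carbinol carbons | COC(=O)C[C@H](c1ccccc1)C1C(OCc2ccccc2)=CC(O[Si](C(C)C)(C(C)C)C(C)C)=C(C(CCc2ccc(O[Si](C(C)C)(C(C)C)C(C)C)cc2)O[Si](CC)(CC)CC)C1=O | intermediate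
24 | methyl (3R)-3-(6-(benzyloxy)-2-hydroxy-3-{1-(triethylsilyloxy)-3-[4-(triisopropylsilyloxy)phenyl]propyl}-4-(triisopropylsilyloxy)phenyl)-3-phenylpropanoate, both carbinol epimers | COC(=O)C[C@H](c1ccccc1)c1c(OCc2ccccc2)cc(O[Si](C(C)C)(C(C)C)C(C)C)c(C(CCc2ccc(O[Si](C(C)C)(C(C)C)C(C)C)cc2)O[Si](CC)(CC)CC)c1O | intermediate
25 | (4R)-5-(benzyloxy)-4-phenyl-8-{1-(triethylsilyloxy)-3-[4-(triisopropylsilyloxy)phenyl]propyl}-7-(triisopropylsilyloxy)-3,4-dihydro-2H-chromen-2-one, both carbinol epimers | O=C1C[C@H](c2ccccc2)c2c(OCc3ccccc3)cc(O[Si](C(C)C)(C(C)C)C(C)C)c(C(CCc3ccc(O[Si](C(C)C)(C(C)C)C(C)C)cc3)O[Si](CC)(CC)CC)c2O1 | intermediate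
26 | (4R)-5-(benzyloxy)-8-{1-hydroxy-3-[4-(triisopropylsilyloxy)phenyl]propyl}-4-phenyl-7-(triisopropylsilyloxy)-3,4-dihydro-2H-chromen-2-one, both carbinol epimers | O=C1C[C@H](c2ccccc2)c2c(OCc3ccccc3)cc(O[Si](C(C)C)(C(C)C)C(C)C)c(C(O)CCc3ccc(O[Si](C(C)C)(C(C)C)C(C)C)cc3)c2O1 | intermediate
27 | (4R)-5-(benzyloxy)-4-phenyl-7-(triisopropylsilyloxy)-8-{3-[4-(triisopropylsilyloxy)phenyl]propanoyl}-3,4-dihydro-2H-chromen-2-one | O=C1C[C@H](c2ccccc2)c2c(OCc3ccccc3)cc(O[Si](C(C)C)(C(C)C)C(C)C)c(C(=O)CCc3ccc(O[Si](C(C)C)(C(C)C)C(C)C)cc3)c2O1 | intermediate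
28 | (4R)-5-(benzyloxy)-7-hydroxy-8-[3-(4-hydroxyphenyl)propanoyl]-4-phenyl-3,4-dihydro-2H-chromen-2-one | O=C1C[C@H](c2ccccc2)c2c(OCc3ccccc3)cc(O)c(C(=O)CCc3ccc(O)cc3)c2O1 | intermediate
29 | (4R)-5,7-dihydroxy-8-[3-(4-hydroxyphenyl)propanoyl]-4-phenyl-3,4-dihydro-2H-chromen-2-one | O=C1C[C@H](c2ccccc2)c2c(O)cc(O)c(C(=O)CCc3ccc(O)cc3)c2O1 | target

**Step count and risks**

Total step count: 14. Longest linear sequence: 11 steps (steps 4, 5, 6, 7, 8, 9, 10, 11, 12, 13, 14).

Steps most likely to fail:

1. Step 9 (Proposed new method). The alkoxy-substituted cyclobutenone is a vinylogous ester and may open to the vinylketene only at temperatures at which the ynol ether is lost by silyl migration or by ionisation at its propargylic silyloxy carbon. The vinylketene may also dimerise faster than it is trapped. The fallback uses known reactions only, sets out from 11 and comes back to the route at 29; regiochemistry is then secured by a chelated hydroxyl instead of by ring construction.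
 - Ester 11 is saponified (LiOH, THF/H2O) to 3-(4-hydroxyphenyl)propanoic acid F1.
 - F1 acylates phloroglucinol (BF3·OEt2, 80 °C, Friedel–Crafts acylation) to 3-(4-hydroxyphenyl)-1-(2,4,6-trihydroxyphenyl)propan-1-one F2.
 - Benzylation (BnBr, 3 equiv, K2CO3, acetone) leaves only the hydroxyl chelated to the ketone and gives 1-[2,4-bis(benzyloxy)-6-hydroxyphenyl]-3-[4-(benzyloxy)phenyl]propan-1-one F3.
 - Esterification of that hydroxyl (propiolic acid, DCC, CH2Cl2, 0 °C) gives 3,5-bis(benzyloxy)-2-{3-[4-(benzyloxy)phenyl]propanoyl}phenyl prop-2-ynoate F4.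
 - Intramolecular 6-endo hydroarylation (PtCl4 cat., dioxane, 60 °C) at the only free position ortho to the ester oxygen gives 5,7-bis(benzyloxy)-8-{3-[4-(benzyloxy)phenyl]propanoyl}-2H-chromen-2-one F5.
 - Asymmetric 1,4-addition of phenylboronic acid (Hayashi–Miyaura reaction; Rh(acac)(C2H4)2, the SEGPHOS enantiomer that delivers 4R, expected to be the R ligand, dioxane/H2O, 60 °C) should give (4R)-5,7-bis(benzyloxy)-8-{3-[4-(benzyloxy)phenyl]propanoyl}-4-phenyl-3,4-dihydro-2H-chromen-2-one F6.
 - Hydrogenolysis (H2, Pd/C, EtOAc) converts F6 into 29.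

2. Step 10. Ring closure may stop short because methanol is not removed from the transesterification equilibrium, or the warm base may expel triethylsilanol from the o-hydroxybenzylic silyl ether before the phenol is acylated. The fallback sets out from 24 and comes back at 25. The methyl ester is cleaved under neutral conditions (Me3SnOH, 1,2-dichloroethane, 70 °C) to (3R)-3-(6-(benzyloxy)-2-hydroxy-3-{1-(triethylsilyloxy)-3-[4-(triisopropylsilyloxy)phenyl]propyl}-4-(triisopropylsilyloxy)phenyl)-3-phenylpropanoic acid F7. F7 is closed by carbodiimide dehydration (EDC·HCl, DMAP cat., CH2Cl2, 0 °C to rt; Steglich-type lactonisation) onto the only free phenol to give 25.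

3. Step 11. The acidic fluoride medium may ionise the electron-rich benzylic C–O bond (elimination towards the styrene or capture by the pendant arene), or an aryl silyl ether may be lost early. The fallback sets out from 25 and comes back at 27. The benzylic triethylsilyl ether is converted directly into the ketone by hydride abstraction with DDQ (CH2Cl2, pH 7 buffer, 0 °C to rt), the known oxidative cleavage of electron-rich benzylic silyl ethers. This skips 26 and makes no new compound (F0).

Further compounds
F1 | step 9 | 3-(4-hydroxyphenyl)propanoic acid | OC(=O)CCc1ccc(O)cc1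
F2 | step 9 | 3-(4-hydroxyphenyl)-1-(2,4,6-trihydroxyphenyl)propan-1-one | O=C(CCc1ccc(O)cc1)c1c(O)cc(O)cc1O
F3 | step 9 | 1-[2,4-bis(benzyloxy)-6-hydroxyphenyl]-3-[4-(benzyloxy)phenyl]propan-1-one | O=C(CCc1ccc(OCc2ccccc2)cc1)c1c(O)cc(OCc2ccccc2)cc1OCc1ccccc1
F4 | step 9 | 3,5-bis(benzyloxy)-2-{3-[4-(benzyloxy)phenyl]propanoyl}phenyl prop-2-ynoate | C#CC(=O)Oc1cc(OCc2ccccc2)cc(OCc2ccccc2)c1C(=O)CCc1ccc(OCc2ccccc2)cc1
F5 | step 9 | 5,7-bis(benzyloxy)-8-{3-[4-(benzyloxy)phenyl]propanoyl}-2H-chromen-2-one | O=C1C=Cc2c(OCc3ccccc3)cc(OCc3ccccc3)c(C(=O)CCc3ccc(OCc4ccccc4)cc3)c2O1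
F6 | step 9 | (4R)-5,7-bis(benzyloxy)-8-{3-[4-(benzyloxy)phenyl]propanoyl}-4-phenyl-3,4-dihydro-2H-chromen-2-one | O=C1C[C@H](c2ccccc2)c2c(OCc3ccccc3)cc(OCc3ccccc3)c(C(=O)CCc3ccc(OCc4ccccc4)cc3)c2O1
F7 | step 10 | (3R)-3-(6-(benzyloxy)-2-hydroxy-3-{1-(triethylsilyloxy)-3-[4-(triisopropylsilyloxy)phenyl]propyl}-4-(triisopropylsilyloxy)phenyl)-3-phenylpropanoic acid | OC(=O)C[C@H](c1ccccc1)c1c(OCc2ccccc2)cc(O[Si](C(C)C)(C(C)C)C(C)C)c(C(CCc2ccc(O[Si](C(C)C)(C(C)C)C(C)C)cc2)O[Si](CC)(CC)CC)c1O
F0 | step 11 | none | none
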